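**Retrosynthetic overview**

1. Cage numbering (2-oxabicyclo[2.2.2]octane): C1 = O–CH, O2, C3 = lactone C=O, C4 = quaternary CMe, C5 = ketone, C6 = CHMe, C7 = CHMe, C8 = spiro carbon (= C2' of the oxane).
2. The last step closes both cage rings from monocyclic seco acid 23 by forming O2–C1 (conjugate lactonisation) and C4–C5 (Dieckmann acylation). The enabling feature is that ring O2–C3–C4–C5–C6–C1 is the sum of a propanoic acid unit (O2, C3, C4: O- and C-nucleophile) and a 2-methyl-enoyl unit (C5, C6, C1: acyl and β-carbon electrophile), both hanging from spiro C8 (the enoyl through C7), so only the six-membered O2→C1 and C4→C5 closures are possible.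
3. 23 comes from aldehyde 18 and phosphonate 21 (Horner–Wadsworth–Emmons); quaternary C8 comes from methyl ketal 13 and propanoate silyl ketene acetal 15 (axial C-glycosylation).
4. The oxane with all five chain stereocentres comes from a tin-mediated syn-aldol of Roche-ester ketone 10 with aldehyde 6 (Evans aldol), then ketalisation.
5. Ring order: oxane (step 9), then δ-lactone and cyclohexanone together (step 18). The acetate is carried from step 10, so the key step ends the synthesis.

Key step: step 18

Assumptions: 2-(diethoxyphosphoryl)propanoic acid 19 is taken as a catalogue compound. Compounds 16, 17, 18, 22, 23 and 24 and the fallback compounds F1, F2, F4, F5, F6, F7 and F8 are mixtures of epimers at the propanoate α-carbon (future C4), drawn without configuration there; this centre becomes a planar enolate carbon in step 18, so its configuration is immaterial.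

**Route**

Step 1
Reactants: 1 (4R)-4-benzyl-3-propanoyl-1,3-oxazolidin-2-one; 2 acetaldehyde
Product: 3 (4R)-4-benzyl-3-[(2R,3S)-3-hydroxy-2-methylbutanoyl]-1,3-oxazolidin-2-one
Conditions: Bu2BOTf, iPr2NEt, CH2Cl2, −78 to 0 °C; then H2O2, MeOH, pH 7 buffer
Reagents that add atoms: none
Why: Evans syn-aldol through the Z-boron enolate and a Zimmerman–Traxler chair, in which the (R)-benzyl auxiliary fixes the enolate face and gives the 2,3-syn (2R,3S) adduct.

Step 2
Reactants: 3
Product: 4 (4R)-4-benzyl-3-[(2R,3S)-2-methyl-3-(triethylsilyloxy)butanoyl]-1,3-oxazolidin-2-one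
Conditions: TESCl, imidazole, DMF, 0 to 23 °C
Reagents that add atoms: chlorotriethylsilane, CC[Si](Cl)(CC)CC
Why: Standard silylation of a secondary alcohol; no stereocentre is touched.

Step 3
Reactants: 4
Product: 5 (2S,3S)-2-methyl-3-(triethylsilyloxy)butan-1-ol
Conditions: LiBH4, MeOH (1 equiv), Et2O, 0 °C
Reagents that add atoms: none
Why: Reductive removal of the auxiliary by hydride attack at the exocyclic imide carbonyl, without epimerisation of the α-centre.

Step 4
Reactants: 5
Product: 6 (2R,3S)-2-methyl-3-(triethylsilyloxy)butanal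
Conditions: Dess–Martin periodinane, pyridine, CH2Cl2, 0 to 23 °C
Reagents that add atoms: none
Why: Buffered Dess–Martin oxidation gives the α-chiral aldehyde without epimerisation; it is used directly.

Step 5
Reactants: 7 methyl (2R)-3-hydroxy-2-methylpropanoate
Product: 8 methyl (2R)-3-(benzyloxy)-2-methylpropanoate
Conditions: benzyl 2,2,2-trichloroacetimidate, TfOH (cat.), CH2Cl2/cyclohexane, 23 °C
Reagents that add atoms: benzyl 2,2,2-trichloroacetimidate, N=C(OCc1ccccc1)C(Cl)(Cl)Cl
Why: Acid-catalysed imidate benzylation avoids base and so cannot racemise or eliminate the β-hydroxy ester.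

Step 6
Reactants: 8
Product: 9 (2R)-3-(benzyloxy)-N-methoxy-N,2-dimethylpropanamide
Conditions: MeONHMe·HCl, iPrMgCl, THF, −20 to 0 °C
Reagents that add atoms: N,O-dimethylhydroxylamine hydrochloride, CNOC.Cl
Why: Weinreb amide formation from the ester through the magnesium amide, fast enough at low temperature to leave the α-centre intact.

Step 7
Reactants: 9
Product: 10 (2R)-1-(benzyloxy)-2-methylpentan-3-one
Conditions: EtMgBr, THF, 0 °C
Reagents that add atoms: ethylmagnesium bromide, CC[Mg]Br
Why: Grignard addition to a Weinreb amide stops at the chelated tetrahedral intermediate and gives the ethyl ketone on work-up.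

Step 8
Reactants: 10; 6
Product: 11 (2R,4S,5R,6S,7S)-1-(benzyloxy)-5-hydroxy-2,4,6-trimethyl-7-(triethylsilyloxy)octan-3-one
Conditions: Sn(OTf)2 (divalent tin), Et3N, CH2Cl2, −78 °C; then 6
Reagents that add atoms: none
Why: Tin-mediated syn-aldol of the benzyloxy ketone: the chelated Z-enolate gives the 2,4-syn-4,5-syn adduct, and the Z-enolate preference for anti-Felkin attack on the α-methyl aldehyde (5,6-anti) is matched with it.

Step 9
Reactants: 11
Product: 12 (2R,3S,4R,5S,6S)-2-[(2R)-1-(benzyloxy)propan-2-yl]-2-methoxy-3,5,6-trimethyloxan-4-ol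
Conditions: camphorsulfonic acid (cat.), MeOH, 0 to 23 °C
Reagents that add atoms: methanol, CO
Why: Acid methanolysis removes the TES ether, the freed C7 hydroxyl closes onto the C3 ketone (hemiketalisation to the oxane), and the hemiketal is trapped as the thermodynamic methyl ketal with axial OMe (anomeric effect) and the large side chain equatorial.

Step 10
Reactants: 12
Product: 13 (2R,3S,4R,5R,6S)-2-[(2R)-1-(benzyloxy)propan-2-yl]-2-methoxy-3,5,6-trimethyloxan-4-yl acetate
Conditions: Ac2O, pyridine, DMAP (cat.), CH2Cl2, 23 °C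
Reagents that add atoms: acetic anhydride, CC(=O)OC(C)=O
Why: Acetylation of the only free hydroxyl installs the target's acetate once the ketone is masked, so no β-elimination can occur.

Step 11
Reactants: 14 tert-butyl propanoate
Product: 15 1-tert-butoxy-1-(trimethylsilyloxy)prop-1-ene (E/Z mixture)
Conditions: LiN(iPr)2 (LDA, commercial solution), THF, −78 °C; then TMSCl
Reagents that add atoms: chlorotrimethylsilane, C[Si](C)(C)Cl
Why: O-silylation of the ester enolate gives the silyl ketene acetal; its geometry is irrelevant because the centre it creates is later enolised.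

Step 12
Reactants: 13; 15
Product: 16 tert-butyl 2-[(2R,3S,4R,5R,6S)-4-acetoxy-2-[(2R)-1-(benzyloxy)propan-2-yl]-3,5,6-trimethyloxan-2-yl]propanoate
Conditions: TMSOTf (0.2 equiv), 2,6-di-tert-butyl-4-methylpyridine, CH2Cl2, −78 °C
Reagents that add atoms: none
Why: Mukaiyama-type C-glycosylation: TMSOTf ionises the ketal to the oxocarbenium ion, and the silyl ketene acetal attacks axially on the half-chair that keeps the C3, C4 and C6 substituents equatorial, setting quaternary C2 of the oxane with the propanoate arm axial.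

Step 13
Reactants: 16
Product: 17 tert-butyl 2-[(2R,3S,4R,5R,6S)-4-acetoxy-2-[(2R)-1-hydroxypropan-2-yl]-3,5,6-trimethyloxan-2-yl]propanoate
Conditions: H2 (1 atm), Pd/C, EtOAc, 23 °C
Reagents that add atoms: none
Why: Hydrogenolysis of the benzyl ether; the acetate, tert-butyl ester and ring ether are inert.

Step 14
Reactants: 17
Product: 18 tert-butyl 2-[(2S,3S,4R,5R,6S)-4-acetoxy-3,5,6-trimethyl-2-[(2S)-1-oxopropan-2-yl]oxan-2-yl]propanoate
Conditions: Dess–Martin periodinane, pyridine, CH2Cl2, 0 to 23 °C
Reagents that add atoms: none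
Why: Buffered Dess–Martin oxidation; the α-centre is flanked by a quaternary carbon and is slow to enolise (the descriptors change only through CIP priorities).

Step 15
Reactants: 19 2-(diethoxyphosphoryl)propanoic acid; 20 1,3-oxazolidin-2-one
Product: 21 3-[2-(diethoxyphosphoryl)propanoyl]-1,3-oxazolidin-2-one
Conditions: DCC, DMAP (cat.), CH2Cl2, 0 to 23 °C
Reagents that add atoms: none
Why: Steglich-type N-acylation of the oxazolidinone by the carbodiimide-activated acid.

Step 16
Reactants: 18; 21
Product: 22 tert-butyl 2-[(2R,3S,4R,5R,6S)-4-acetoxy-3,5,6-trimethyl-2-[(2R,3E)-4-methyl-5-oxo-5-(2-oxo-1,3-oxazolidin-3-yl)pent-3-en-2-yl]oxan-2-yl]propanoate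
Conditions: LiCl, iPr2NEt, MeCN, 23 °C
Reagents that add atoms: none
Why: Masamune–Roush Horner–Wadsworth–Emmons olefination: the α-methyl phosphonate gives the (E)-trisubstituted enoyl imide, and the mild amine base spares the acetate and the aldehyde α-centre.

Step 17
Reactants: 22
Product: 23 2-[(2R,3S,4R,5R,6S)-4-acetoxy-3,5,6-trimethyl-2-[(2R,3E)-4-methyl-5-oxo-5-(2-oxo-1,3-oxazolidin-3-yl)pent-3-en-2-yl]oxan-2-yl]propanoic acid
Conditions: TFA, CH2Cl2 (1:4), 0 °C
Reagents that add atoms: none
Why: Acidolysis of the tert-butyl ester (loss of 2-methylpropene) frees the acid; the imide, the acetate and the enoyl unit are acid-stable.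

Step 18
Reactants: 23
Product: 26 (1S,3'S,4R,4'R,5'R,6S,6'S,7R,8S)-3',4,5',6,6',7-hexamethyl-3,5-dioxospiro[2-oxabicyclo[2.2.2]octane-8,2'-oxan]-4'-yl acetate (target), via δ-lactone imide 24 (not isolated), via lithium lactone enolate 25 (not isolated)
Conditions: iPr2NEt (0.3 equiv), MgBr2·OEt2 (0.2 equiv), THF, 23 °C; then LiN(SiMe3)2 (LiHMDS, 1.2 equiv), −78 °C; AcOH, −78 °C
Reagents that add atoms: none
Why: Proposed new method: catalytic amine with MgBr2 (two-point activation of the imide) lets the carboxylic acid add 6-exo-trig to the β-carbon of the enoyl imide to give δ-lactone 24 (closest known type: oxa-Michael lactonisation of enone and enoyl-imide acids), and LiN(SiMe3)2 then deprotonates the lactone α-CH, whose enolate 25 attacks the imide carbonyl 6-(enolexo)-exo-trig and expels lithium oxazolidinide (closest known type: Dieckmann cyclisation of O-acyl aldol imides to pyran-2,4-diones). The δ-lactone ring thus closes through the O2–C1 bond and the cyclohexanone ring through the C4–C5 bond, which together make the bicyclo[2.2.2]octane. C1 is set trans to the C7 methyl by a chair-like transition state with both groups equatorial, which is also the thermodynamic outcome of the reversible addition; C6 is set by protonation of the chelated Z-imide enolate anti to the C7 branch under 1,3-allylic strain control, and this is the epimer that places its methyl over the unsubstituted lactone oxygen in the cage. Quaternary C4 is dictated by the tether, since the planar enolate can reach the acyl carbon only on the face that carries the C1 side chain, so both C4 epimers of 23 converge. The step needs regioselective enolisation of the lactone: the α-branched imide CH is shielded by 1,3-allylic strain, the acetate CH3 is less acidic than the lactone CH, and the cold acetic acid quench keeps the product ketone from β-eliminating its lactone oxygen. The tether through C7 and spiro C8 rules out the usual reverse pairing (C-attack at the β-carbon, O-attack at the acyl carbon), which would need four- and eight-membered rings.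

**Compound list**

1 | (4R)-4-benzyl-3-propanoyl-1,3-oxazolidin-2-one | CCC(=O)N1[C@H](Cc2ccccc2)COC1=O | starting material
2 | acetaldehyde | CC=O | starting material
3 | (4R)-4-benzyl-3-[(2R,3S)-3-hydroxy-2-methylbutanoyl]-1,3-oxazolidin-2-one | C[C@H](O)[C@@H](C)C(=O)N1[C@H](Cc2ccccc2)COC1=O | intermediate
4 | (4R)-4-benzyl-3-[(2R,3S)-2-methyl-3-(triethylsilyloxy)butanoyl]-1,3-oxazolidin-2-one | C[C@H](O[Si](CC)(CC)CC)[C@@H](C)C(=O)N1[C@H](Cc2ccccc2)COC1=O | intermediate
5 | (2S,3S)-2-methyl-3-(triethylsilyloxy)butan-1-ol | C[C@H](O[Si](CC)(CC)CC)[C@@H](C)CO | intermediate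
6 | (2R,3S)-2-methyl-3-(triethylsilyloxy)butanal | C[C@H](O[Si](CC)(CC)CC)[C@@H](C)C=O | intermediate
7 | methyl (2R)-3-hydroxy-2-methylpropanoate (Roche ester) | COC(=O)[C@H](C)CO | starting material
8 | methyl (2R)-3-(benzyloxy)-2-methylpropanoate | COC(=O)[C@H](C)COCc1ccccc1 | intermediate
9 | (2R)-3-(benzyloxy)-N-methoxy-N,2-dimethylpropanamide | CON(C)C(=O)[C@H](C)COCc1ccccc1 | intermediate
10 | (2R)-1-(benzyloxy)-2-methylpentan-3-one | CCC(=O)[C@H](C)COCc1ccccc1 | intermediate
11 | (2R,4S,5R,6S,7S)-1-(benzyloxy)-5-hydroxy-2,4,6-trimethyl-7-(triethylsilyloxy)octan-3-one | C[C@H](O[Si](CC)(CC)CC)[C@@H](C)[C@@H](O)[C@H](C)C(=O)[C@H](C)COCc1ccccc1 | intermediate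
12 | (2R,3S,4R,5S,6S)-2-[(2R)-1-(benzyloxy)propan-2-yl]-2-methoxy-3,5,6-trimethyloxan-4-ol | O[C@@H]1[C@H](C)[C@H](C)O[C@](OC)([C@H](C)COCc2ccccc2)[C@H]1C | intermediate
13 | (2R,3S,4R,5R,6S)-2-[(2R)-1-(benzyloxy)propan-2-yl]-2-methoxy-3,5,6-trimethyloxan-4-yl acetate | CC(=O)O[C@@H]1[C@H](C)[C@H](C)O[C@](OC)([C@H](C)COCc2ccccc2)[C@H]1C | intermediate
14 | tert-butyl propanoate | CCC(=O)OC(C)(C)C | starting material
15 | 1-tert-butoxy-1-(trimethylsilyloxy)prop-1-ene (E/Z mixture) | CC=C(OC(C)(C)C)O[Si](C)(C)C | intermediate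
16 | tert-butyl 2-[(2R,3S,4R,5R,6S)-4-acetoxy-2-[(2R)-1-(benzyloxy)propan-2-yl]-3,5,6-trimethyloxan-2-yl]propanoate (α-epimers) | CC(=O)O[C@@H]1[C@H](C)[C@H](C)O[C@](C(C)C(=O)OC(C)(C)C)([C@H](C)COCc2ccccc2)[C@H]1C | intermediate
17 | tert-butyl 2-[(2R,3S,4R,5R,6S)-4-acetoxy-2-[(2R)-1-hydroxypropan-2-yl]-3,5,6-trimethyloxan-2-yl]propanoate (α-epimers) | CC(=O)O[C@@H]1[C@H](C)[C@H](C)O[C@](C(C)C(=O)OC(C)(C)C)([C@H](C)CO)[C@H]1C | intermediate
18 | tert-butyl 2-[(2S,3S,4R,5R,6S)-4-acetoxy-3,5,6-trimethyl-2-[(2S)-1-oxopropan-2-yl]oxan-2-yl]propanoate (α-epimers) | CC(=O)O[C@@H]1[C@H](C)[C@H](C)O[C@](C(C)C(=O)OC(C)(C)C)([C@H](C)C=O)[C@H]1C | intermediate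
19 | 2-(diethoxyphosphoryl)propanoic acid | CCOP(=O)(OCC)C(C)C(=O)O | starting material
20 | 1,3-oxazolidin-2-one | O=C1NCCO1 | starting material
21 | 3-[2-(diethoxyphosphoryl)propanoyl]-1,3-oxazolidin-2-one | CCOP(=O)(OCC)C(C)C(=O)N1CCOC1=O | intermediate
22 | tert-butyl 2-[(2R,3S,4R,5R,6S)-4-acetoxy-3,5,6-trimethyl-2-[(2R,3E)-4-methyl-5-oxo-5-(2-oxo-1,3-oxazolidin-3-yl)pent-3-en-2-yl]oxan-2-yl]propanoate (α-epimers) | CC(=O)O[C@@H]1[C@H](C)[C@H](C)O[C@](C(C)C(=O)OC(C)(C)C)([C@H](C)/C=C(\C)C(=O)N2CCOC2=O)[C@H]1C | intermediate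
23 | 2-[(2R,3S,4R,5R,6S)-4-acetoxy-3,5,6-trimethyl-2-[(2R,3E)-4-methyl-5-oxo-5-(2-oxo-1,3-oxazolidin-3-yl)pent-3-en-2-yl]oxan-2-yl]propanoic acid (α-epimers; seco acid) | CC(=O)O[C@@H]1[C@H](C)[C@H](C)O[C@](C(C)C(=O)O)([C@H](C)/C=C(\C)C(=O)N2CCOC2=O)[C@H]1C | intermediate
24 | δ-lactone imide: 4-acetoxy-2,3,5,7,11-pentamethyl-8-oxo-10-[(2S)-1-oxo-1-(2-oxo-1,3-oxazolidin-3-yl)propan-2-yl]-1,9-dioxaspiro[5.5]undecane, configuration as in the SMILES (lactone O–CH of S configuration, C7 epimers) | CC(=O)O[C@@H]1[C@H](C)[C@H](C)O[C@]2([C@H](C)[C@H](OC(=O)C2C)[C@H](C)C(=O)N3CCOC3=O)[C@H]1C | intermediate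
25 | lithium enolate of the lactone carbonyl of 24 (O–Li ketene acetal, C7=C8 of the spiro numbering) | CC(=O)O[C@@H]1[C@H](C)[C@H](C)O[C@]2([C@H](C)[C@H](OC(=C2C)O[Li])[C@H](C)C(=O)N3CCOC3=O)[C@H]1C | intermediate
26 | (1S,3'S,4R,4'R,5'R,6S,6'S,7R,8S)-3',4,5',6,6',7-hexamethyl-3,5-dioxospiro[2-oxabicyclo[2.2.2]octane-8,2'-oxan]-4'-yl acetate | CC(=O)O[C@@H]1[C@H](C)[C@H](C)O[C@]2([C@H](C)[C@@H]3OC(=O)[C@@]2(C)C(=O)[C@H]3C)[C@H]1C | target

**Step count and risks**

Total step count: 18. Longest linear sequence: 13 steps (1–4, 8–10, 12–14, 16–18).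

Steps most likely to fail:

1. Step 18 (Proposed new method). What may go wrong: the base may deprotonate the imide α-carbon instead of the lactone, which returns the open carboxylate by retro-oxa-Michael. The product ketone may also be enolised by residual base and lose its lactone oxygen by β-elimination, and protonation at C6 may be unselective. Fallback from 18, returning at 26, by known reactions only. Aldehyde 18 is added to the lithium Z-enolate of N-methoxy-N-methylpropanamide in THF at −78 °C, and the anti-Felkin syn-aldol addition should give the β-hydroxy Weinreb amide F1, whose amide α-CH is less acidic than an ester α-CH. TFA then cleaves the tert-butyl ester of F1 and the resulting hydroxy acid is lactonised with EDC·HCl and DMAP to the δ-lactone Weinreb amide F2, so that the lactone is closed by O-acylation of the aldol oxygen. LiN(SiMe3)2 in THF at −78 °C should enolise the lactone of F2 and the enolate adds to the Weinreb amide through a chelated tetrahedral intermediate that releases the ketone only on work-up, which gives the cage ketone F3, the C6 epimer of the target. Finally F3 is treated with p-TsOH (cat.) in CHCl3 at 40 °C, which should equilibrate C6 through the enol to 26.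

2. Step 12. What may go wrong: the hindered oxocarbenium ion may lose a proton to an enol ether faster than it is trapped, which scrambles the two α-methyl centres, or it may not react at all at the neopentyl-like centre. Fallback from 13, returning at 16. Ketal 13 is treated with (E)-crotyltrimethylsilane and TMSOTf in CH2Cl2 at −78 °C, a smaller π-nucleophile that should add axially and give the but-3-en-2-yl C-glycoside F4, again as a mixture at the new CH centre. Ozonolysis of F4 with O3 and then PPh3 gives the aldehyde F5, Pinnick oxidation of F5 with NaClO2, NaH2PO4 and 2-methylbut-2-ene gives the carboxylic acid F6, and esterification of F6 with tert-butyl 2,2,2-trichloroacetimidate in CH2Cl2/cyclohexane at 23 °C gives 16.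

3. Step 16. What may go wrong: olefination of the neopentyl-type α-branched aldehyde may be slow, so that the basic medium epimerises the α-centre or opens the oxane by β-elimination of the ring oxygen. Fallback from 18, returning at 22. Aldehyde 18 is heated with the neutral ylide 2-(triphenylphosphoranylidene)propanal in toluene at 80 °C to give the (E)-enal F7, without any added base. Pinnick oxidation of F7 gives the (E)-enoic acid F8, and the pivaloyl mixed anhydride of F8 (PivCl, Et3N) acylates oxazolidin-2-one 20 in the presence of LiCl to give 22.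

Further compounds
F1 | step 18 | tert-butyl 2-[4-acetoxy-2-[(2R,3S,4R)-3-hydroxy-5-[methoxy(methyl)amino]-4-methyl-5-oxopentan-2-yl]-3,5,6-trimethyloxan-2-yl]propanoate (ring configuration as in 18; syn aldol) | CC(=O)O[C@@H]1[C@H](C)[C@H](C)O[C@](C(C)C(=O)OC(C)(C)C)([C@H](C)[C@H](O)[C@@H](C)C(=O)N(C)OC)[C@H]1C
F2 | step 18 | δ-lactone Weinreb amide, the C6 epimer of 24 with N(OMe)Me in place of the oxazolidinone | CC(=O)O[C@@H]1[C@H](C)[C@H](C)O[C@]2([C@H](C)[C@H](OC(=O)C2C)[C@@H](C)C(=O)N(C)OC)[C@H]1C
F3 | step 18 | C6 epimer of target 26 | CC(=O)O[C@@H]1[C@H](C)[C@H](C)O[C@]2([C@H](C)[C@@H]3OC(=O)[C@@]2(C)C(=O)[C@@H]3C)[C@H]1C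
F4 | step 12 | 2-[(2R)-1-(benzyloxy)propan-2-yl]-2-(but-3-en-2-yl)-3,5,6-trimethyloxan-4-yl acetate (ring configuration as in 16) | CC(=O)O[C@@H]1[C@H](C)[C@H](C)O[C@](C(C)C=C)([C@H](C)COCc2ccccc2)[C@H]1C
F5 | step 12 | 2-[(2R)-1-(benzyloxy)propan-2-yl]-3,5,6-trimethyl-2-(1-oxopropan-2-yl)oxan-4-yl acetate | CC(=O)O[C@@H]1[C@H](C)[C@H](C)O[C@](C(C)C=O)([C@H](C)COCc2ccccc2)[C@H]1C
F6 | step 12 | 2-[4-acetoxy-2-[(2R)-1-(benzyloxy)propan-2-yl]-3,5,6-trimethyloxan-2-yl]propanoic acid | CC(=O)O[C@@H]1[C@H](C)[C@H](C)O[C@](C(C)C(=O)O)([C@H](C)COCc2ccccc2)[C@H]1C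
F7 | step 16 | tert-butyl 2-[4-acetoxy-3,5,6-trimethyl-2-[(2R,3E)-4-methyl-5-oxopent-3-en-2-yl]oxan-2-yl]propanoate | CC(=O)O[C@@H]1[C@H](C)[C@H](C)O[C@](C(C)C(=O)OC(C)(C)C)([C@H](C)/C=C(\C)C=O)[C@H]1C
F8 | step 16 | (2E,4R)-4-[4-acetoxy-2-(1-tert-butoxy-1-oxopropan-2-yl)-3,5,6-trimethyloxan-2-yl]-2-methylpent-2-enoic acid | CC(=O)O[C@@H]1[C@H](C)[C@H](C)O[C@](C(C)C(=O)OC(C)(C)C)([C@H](C)/C=C(\C)C(=O)O)[C@H]1C
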